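The readings come from a simulation for an exercise; noise was put on by code.

I decided to leave Thursday's flask at its 20 °C and to hand over the bench with this note, which reckons every flask by one clock.

| flask | starting material | temperature | remark | time |
|---|---|---|---|---|
| summer | 0.67 M | 12 °C | run made earlier |  |
| winter | 0.94 M | 51 °C | run made earlier |  |
| Tuesday's | 1.5 M | 65 °C |  | 10 h |
| Monday's | 0.80 M | −5 °C |  | 10 h |
| Sunday's | 1.5 M | 50 °C |  | 10 h |
| Thursday's | 1.0 M | 20 °C |  | 10 h |
| Saturday's | 1.5 M | 35 °C |  | 10 h |

- summer (time / h: target / %, isomer of the product / %): 1.50: 1.5, 1.4; 3.00: 3.1, 2.7; 6.00: 5.8, 4.2; 12.0: 10.4, 8.5; 25.0: 19.3, 16.0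
- winter (time / h: target / %, isomer of the product / %): 0.250: 21.2, 19.4; 0.417: 21.5, 28.0; 0.833: 19.0, 40.9; 2.00: 16.9, 49.7; 4.00: 16.5, 50.0

(scatter of a reading: 0.3 percentage points)

1. ranking by share of target in all that became target or isomer of the product, from high to low, at 10 h (Tuesday's / Monday's / Sunday's / Thursday's / Saturday's)
2. the same order at 30 min (Tuesday's / Monday's / Sunday's / Thursday's / Saturday's)
3. the share of target in all that became target or isomer of the product of the flask you put first, at 10 h
4. the share of target in all that became target or isomer of the product of the flask you put last, at 10 h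



Target and isomer of the product both appeared from the first readings, and in the winter run the readings came to rest at a plateau, so I separated a kinetic share from a plateau share (kinetic against thermodynamic control). Taking the loss as first order in [starting material], the last summer reading gave 0.0174 h⁻¹ and the first winter reading 2.08 h⁻¹, hence an activation energy of 94.3 kJ mol⁻¹ and a half-life of 13.4 h in Thursday's flask. Thursday's 10 h therefore held 0.744 half-lives, the run time divided by the half-life of starting material at the flask's temperature. Because that stayed below one, I told my successor to expect 59.7% of the starting material still there in Thursday's flask. For the share of target in that flask I made a separate estimate, taking the share at the last summer reading, 54.7%. I also said not to warm it, because at Saturday's 35 °C the half-life shrank to 2.05 h, which made 4.89 half-lives. For the bottom of the ranking I took the winter plateau share, 24.8%.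

The forecast gave Thursday's > Monday's > Saturday's > Tuesday's > Sunday's at 10 h and Saturday's > Thursday's > Monday's > Sunday's > Tuesday's at 30 min, with 57% (54% to 60%) and 24.8% (23.5% to 26%), holding that “Hotter slightly favours target”. The flasks gave Thursday's > Monday's > Saturday's > Sunday's > Tuesday's and Saturday's > Thursday's > Monday's > Sunday's > Tuesday's, with 53.9% at the top and 19.4% at the bottom, lower than my plateau share.

    starting material ⇌ target (K = 1.20, k = 0.290 h⁻¹, Ea = 106 kJ mol⁻¹, ΔH = −46.0 kJ mol⁻¹)
    starting material ⇌ isomer of the product (K = 2.50, k = 0.140 h⁻¹, Ea = 93.0 kJ mol⁻¹, ΔH = −26.0 kJ mol⁻¹)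
    target ⇌ isomer of the product (k = 0.300 h⁻¹, Ea = 89.0 kJ mol⁻¹)
    (constants at 35 °C)

Thursday's flask kept 58.4% of its starting material at 10.0 h, where my 0.744 half-lives had given 59.7%. The neighbouring flask, like Thursday's but kept at 35 °C, had 4.89 half-lives on the same clock, more than Thursday's. It held 22.2% of starting material and 51.8% of isomer of the product, and its share of target was 33.4%.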